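**Retrosynthetic overview** (guaiane numbering: five-membered ring C1–C5; seven-membered ring C1, C5–C10; C8 carries the ester oxygen; C11 is the side-chain carbinol carbon; α is the face of H-5)
1. Target ⇒ diol 18 + O-acetyl-p-coumaric acid 19 (C8–O ester); C11 carbinol ⇒ tert-butyl ester + 2 MeLi; the C4 and C7 stereocentres ⇒ one 8α-hydroxyl-directed hydrogenation of the 4(15),6-diene 16.
2. Enabling feature: in the seven-membered ring the sp3–sp3 bond C8–C9 lies between the tetrasubstituted C1=C10 alkene and the C6=C7 alkene of 15, a cyclohepta-1,4-diene whose C5 is bonded to both C1 and C6. This is the retron of a cis-1,6-dialkenylbicyclo[3.1.0]hexane (cyclopropane C1–C5–C6).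
3. C8–C9 is therefore made by a [3,3] divinylcyclopropane rearrangement of 14, which also places the C1=C10 alkene and relays the configuration of C5 to C8.
4. 14 ⇒ bicyclic ketone 11 (Wittig; formylation/O-alkylation); 11 ⇒ acyclic diazoketone 10 by enantioselective intramolecular cyclopropanation; 10 ⇒ alkyne 1 by syn-diboration and two Suzuki couplings.
5. Ring order: cyclopentane and cyclopropane together (step 5), then the cycloheptadiene at the expense of the cyclopropane (step 8); no ring is formed afterwards.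

Key step: step 8

Remark (assumption): the sense of asymmetric induction of the copper–bis(oxazoline) catalyst in step 5 is not predicted here; it is assigned in a pilot run and the ligand antipode that delivers (1R,5R,6R)-11 is used.

**Step 1**
Reactants: 1 methyl pent-4-ynoate; 2 bis(pinacolato)diboron
Product: 3 methyl (4E)-4,5-bis(4,4,5,5-tetramethyl-1,3,2-dioxaborolan-2-yl)pent-4-enoate (the two boryl groups cis)
Conditions: Pt(PPh3)4 (3 mol%), DMF, 80 °C
Reagents that add atoms: none
Why: Zerovalent-platinum-catalysed syn-diboration of a terminal alkyne, an ester-tolerant known reaction type, places both boryl groups cis and thereby fixes the later alkene geometry; no stereocentre is formed.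

**Step 2**
Reactants: 3 methyl (4E)-4,5-bis(pinacolboryl)pent-4-enoate; 4 tert-butyl bromoacetate; 5 2-bromopropene
Product: 7 1-tert-butyl 7-methyl (3Z)-4-(prop-1-en-2-yl)hept-3-enedioate, via mono-coupled alkenylboronate 6 (not isolated)
Conditions: 4, Pd(OAc)2, P(o-tol)3, K3PO4, THF–H2O, 25 °C; then 5, PdCl2(dppf), 50 °C
Reagents that add atoms: none
Why: Sequential Suzuki–Miyaura couplings of a 1,2-bis(boryl)alkene, in which the terminal C–B bond reacts first (with the α-bromo ester) and the internal one second (with the alkenyl bromide), both with retention, so that the isopropenyl group and the CH2CO2tBu arm should end cis on the trisubstituted alkene.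

**Step 3**
Reactants: 7 1-tert-butyl 7-methyl (3Z)-4-(prop-1-en-2-yl)hept-3-enedioate
Product: 8 (4Z)-7-tert-butoxy-7-oxo-4-(prop-1-en-2-yl)hept-4-enoic acid
Conditions: LiOH (1.1 equiv), THF–H2O, 0 °C; then 1 M HCl to pH 4
Reagents that add atoms: lithium hydroxide, [Li+].[OH-]
Why: Saponification differentiates the two carboxyl termini, because hydroxide attacks the unhindered methyl ester while the tert-butyl ester is sterically shielded.

**Step 4**
Reactants: 8 (4Z)-7-tert-butoxy-7-oxo-4-(prop-1-en-2-yl)hept-4-enoic acid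
Product: 10 tert-butyl (3Z)-8-diazo-7-oxo-4-(prop-1-en-2-yl)oct-3-enoate, via mixed isobutyl carbonic anhydride 9 (not isolated)
Conditions: i-BuOCOCl, Et3N, THF, −15 °C; then CH2N2, Et2O, 0 °C
Reagents that add atoms: diazomethane, C=[N+]=[N-]
Why: Acylation of diazomethane by a mixed carbonic anhydride (first stage of the Arndt–Eistert protocol) should give the α-diazoketone under non-acidic conditions that the diene and the tert-butyl ester tolerate.

**Step 5**
Reactants: 10 tert-butyl (3Z)-8-diazo-7-oxo-4-(prop-1-en-2-yl)oct-3-enoate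
Product: 11 tert-butyl 2-[(1R,5R,6R)-2-oxo-5-(prop-1-en-2-yl)bicyclo[3.1.0]hexan-6-yl]acetate
Conditions: CuOTf (5 mol%), 2,2′-(propane-2,2-diyl)bis(4-tert-butyl-4,5-dihydro-1,3-oxazole) (6 mol%, the antipode that delivers 11), CH2Cl2, slow addition of 10, 0 → 20 °C
Reagents that add atoms: none
Why: Intramolecular cyclopropanation of the copper carbene from a diazoketone onto the proximal trisubstituted alkene of the diene forms the five- and three-membered rings together; the addition is stereospecific (the cis relation of isopropenyl and CH2CO2tBu in 10 becomes the bridgehead/exo cis relation), and the chiral bis(oxazoline) ligand selects the alkene face, setting C1, C5 and C6 in absolute terms.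

**Step 6**
Reactants: 11 tert-butyl 2-[(1R,5R,6R)-2-oxo-5-(prop-1-en-2-yl)bicyclo[3.1.0]hexan-6-yl]acetate
Product: 12 tert-butyl 2-[(1S,5R,6R)-2-methylidene-5-(prop-1-en-2-yl)bicyclo[3.1.0]hexan-6-yl]acetate
Conditions: Ph3PCH3Br, KOtBu, THF, 0 → 20 °C
Reagents that add atoms: methyltriphenylphosphonium bromide, C[P+](c1ccccc1)(c1ccccc1)c1ccccc1.[Br-]
Why: Wittig methylenation of the cyclopropyl ketone (the transformation that converts sabina ketone into sabinene) removes the carbonyl before any rearrangement-competent diene exists and leaves the 4(15)-methylidene group as the later source of the C4 methyl stereocentre.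

**Step 7**
Reactants: 12 tert-butyl 2-[(1S,5R,6R)-2-methylidene-5-(prop-1-en-2-yl)bicyclo[3.1.0]hexan-6-yl]acetate
Product: 14 tert-butyl (2E)-3-(methoxymethoxy)-2-[(1S,5S,6R)-2-methylidene-5-(prop-1-en-2-yl)bicyclo[3.1.0]hexan-6-yl]prop-2-enoate, via potassium formyl-ester enolate 13 (not isolated)
Conditions: KN(SiMe3)2 (2.2 equiv), THF, −78 °C; HCO2Et, −78 → 0 °C; then DMF, MOMCl, −20 → 0 °C
Reagents that add atoms: ethyl formate, CCOC=O; chloromethyl methyl ether, COCCl
Why: Claisen-type formylation of the ester enolate, then O-alkylation of the potassium enolate by a hard electrophile in DMF (the conditions that give (E)-β-alkoxyacrylates in β-methoxyacrylate chemistry), should install the second alkenyl group with its oxygen cis to the cyclopropane carbon.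

**Step 8**
Reactants: 14 tert-butyl (2E)-3-(methoxymethoxy)-2-[(1S,5S,6R)-2-methylidene-5-(prop-1-en-2-yl)bicyclo[3.1.0]hexan-6-yl]prop-2-enoate
Product: 15 tert-butyl (3aS,6S)-6-(methoxymethoxy)-8-methyl-3-methylidene-1,2,3,3a,6,7-hexahydroazulene-5-carboxylate
Conditions: toluene (degassed, trace BHT, base-washed glass), 120 °C, sealed tube
Reagents that add atoms: none
Why: Thermal [3,3]-sigmatropic (Cope) rearrangement of the cis-1,2-dialkenylcyclopropane unit: the strained C1–C6 cyclopropane bond breaks while C8–C9 forms through the boat transition state in which the isopropenyl and alkoxyacrylate groups lie over the three-membered ring, and strain release makes the step irreversible. The closest known reaction type is the divinylcyclopropane–cycloheptadiene rearrangement of 1,6-dialkenylbicyclo[3.1.0]hexanes to hydroazulenes. The seven-membered ring is closed by a concerted six-electron suprafacial–suprafacial ring expansion (three-membered ring plus the two alkenyl arms), not by cyclisation of an open chain. The only new stereocentre, C8, is controlled by the (E) geometry of the enol ether: the oxygen occupies the inward position of the boat and therefore ends cis to H-5 (α), while C5 keeps its configuration and the stereocentres at C1 and C6 are consumed. The step needs the boat pathway of the C1/C6 alkenyl pair to beat homolytic epimerisation and any other sigmatropic shift, which the fused cyclopentane secures by locking these two alkenyl groups cis (bridgehead and exo) while the exocyclic methylidene is held trans to both; the positions of the new alkenes (tetrasubstituted C1=C10, C6=C7) follow from the bond shift itself. The inward alkoxy group is expected to retard the reaction, hence 120 °C rather than ambient temperature.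

**Step 9**
Reactants: 15 tert-butyl (3aS,6S)-6-(methoxymethoxy)-8-methyl-3-methylidene-1,2,3,3a,6,7-hexahydroazulene-5-carboxylate
Product: 16 tert-butyl (3aS,6S)-6-hydroxy-8-methyl-3-methylidene-1,2,3,3a,6,7-hexahydroazulene-5-carboxylate
Conditions: ZnBr2, n-PrSH, CH2Cl2, 0 °C
Reagents that add atoms: none
Why: Lewis-acid/thiol cleavage of the methoxymethyl ether (ZnBr2 activates the acetal, the thiol captures the methoxymethyl cation) should free the C8 hydroxyl without Brønsted acid or base, which the skipped triene would not tolerate, and touches no stereocentre.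

**Step 10**
Reactants: 16 tert-butyl (3aS,6S)-6-hydroxy-8-methyl-3-methylidene-1,2,3,3a,6,7-hexahydroazulene-5-carboxylate
Product: 17 tert-butyl (3S,3aS,5S,6S)-6-hydroxy-3,8-dimethyl-1,2,3,3a,4,5,6,7-octahydroazulene-5-carboxylate
Conditions: H2 (1 atm), [Ir(cod)(PCy3)(py)]PF6 (5 mol%), CH2Cl2, 0 → 20 °C
Reagents that add atoms: none
Why: Hydroxyl-directed homogeneous hydrogenation, in which the 8α-hydroxyl binds the cationic iridium centre and delivers H2 to the α face of the C6=C7 enoate (H-7 cis to OH, ester trans), while the unhindered exocyclic alkene is reduced from the same less hindered α face (anti to C6) to give the β-methyl at C4, and the tetrasubstituted C1=C10 alkene should be left untouched.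

**Step 11**
Reactants: 17 tert-butyl (3S,3aS,5S,6S)-6-hydroxy-3,8-dimethyl-1,2,3,3a,4,5,6,7-octahydroazulene-5-carboxylate
Product: 18 (3S,3aS,5S,6S)-5-(2-hydroxypropan-2-yl)-3,8-dimethyl-1,2,3,3a,4,5,6,7-octahydroazulen-6-ol
Conditions: MeLi (5 equiv), THF, −78 → 0 °C; then H2O
Reagents that add atoms: methyllithium, [Li]C
Why: Double addition of methyllithium to the ester (through the methyl ketone) builds the C11 dimethylcarbinol, the lithium alkoxide of the C8 hydroxyl forming first and protecting C7 against elimination.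

**Step 12**
Reactants: 18 (3S,3aS,5S,6S)-5-(2-hydroxypropan-2-yl)-3,8-dimethyl-1,2,3,3a,4,5,6,7-octahydroazulen-6-ol; 19 (2E)-3-[4-(acetyloxy)phenyl]prop-2-enoic acid
Product: 20 (3S,3aS,5S,6S)-5-(2-hydroxypropan-2-yl)-3,8-dimethyl-1,2,3,3a,4,5,6,7-octahydroazulen-6-yl (2E)-3-[4-(acetyloxy)phenyl]prop-2-enoate
Conditions: DCC, DMAP (cat.), CH2Cl2, 0 → 20 °C
Reagents that add atoms: none
Why: Steglich esterification (carbodiimide activation, DMAP acyl transfer) should acylate the secondary C8 hydroxyl with retention, the tertiary C11 hydroxyl being too hindered to react.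

**Step 13**
Reactants: 20 (3S,3aS,5S,6S)-5-(2-hydroxypropan-2-yl)-3,8-dimethyl-1,2,3,3a,4,5,6,7-octahydroazulen-6-yl (2E)-3-[4-(acetyloxy)phenyl]prop-2-enoate
Product: 21 (3S,3aS,5S,6S)-5-(2-hydroxypropan-2-yl)-3,8-dimethyl-1,2,3,3a,4,5,6,7-octahydroazulen-6-yl (2E)-3-(4-hydroxyphenyl)prop-2-enoate
Conditions: K2CO3 (0.2 equiv), MeOH, 0 °C
Reagents that add atoms: none
Why: Base-catalysed methanolysis should cleave the activated aryl acetate much faster than the hindered secondary cinnamate, releasing the phenol of the target.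

**Compound list**
1 | methyl pent-4-ynoate | C#CCCC(=O)OC | starting material
2 | bis(pinacolato)diboron | CC1(C)OB(OC1(C)C)B1OC(C)(C)C(C)(C)O1 | starting material
3 | methyl (4E)-4,5-bis(4,4,5,5-tetramethyl-1,3,2-dioxaborolan-2-yl)pent-4-enoate (boryl groups cis) | COC(=O)CC/C(B1OC(C)(C)C(C)(C)O1)=C/B1OC(C)(C)C(C)(C)O1 | intermediate
4 | tert-butyl bromoacetate | CC(C)(C)OC(=O)CBr | starting material
5 | 2-bromopropene | C=C(C)Br | starting material
6 | 1-tert-butyl 7-methyl (3E)-4-(4,4,5,5-tetramethyl-1,3,2-dioxaborolan-2-yl)hept-3-enedioate | COC(=O)CC/C(B1OC(C)(C)C(C)(C)O1)=C/CC(=O)OC(C)(C)C | intermediate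
7 | 1-tert-butyl 7-methyl (3Z)-4-(prop-1-en-2-yl)hept-3-enedioate | COC(=O)CC/C(C(C)=C)=C/CC(=O)OC(C)(C)C | intermediate
8 | (4Z)-7-tert-butoxy-7-oxo-4-(prop-1-en-2-yl)hept-4-enoic acid | OC(=O)CC/C(C(C)=C)=C/CC(=O)OC(C)(C)C | intermediate
9 | (4Z)-7-tert-butoxy-7-oxo-4-(prop-1-en-2-yl)hept-4-enoic 2-methylpropyl carbonic anhydride | CC(C)COC(=O)OC(=O)CC/C(C(C)=C)=C/CC(=O)OC(C)(C)C | intermediate
10 | tert-butyl (3Z)-8-diazo-7-oxo-4-(prop-1-en-2-yl)oct-3-enoate | [N-]=[N+]=CC(=O)CC/C(C(C)=C)=C/CC(=O)OC(C)(C)C | intermediate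
11 | tert-butyl 2-[(1R,5R,6R)-2-oxo-5-(prop-1-en-2-yl)bicyclo[3.1.0]hexan-6-yl]acetate (6-exo) | C=C(C)[C@@]12CCC(=O)[C@@H]1[C@H]2CC(=O)OC(C)(C)C | intermediate
12 | tert-butyl 2-[(1S,5R,6R)-2-methylidene-5-(prop-1-en-2-yl)bicyclo[3.1.0]hexan-6-yl]acetate | C=C(C)[C@@]12CCC(=C)[C@@H]1[C@H]2CC(=O)OC(C)(C)C | intermediate
13 | potassium (1E)-3-tert-butoxy-2-[(1S,5S,6R)-2-methylidene-5-(prop-1-en-2-yl)bicyclo[3.1.0]hexan-6-yl]-3-oxoprop-1-en-1-olate | C=C(C)[C@@]12CCC(=C)[C@@H]1[C@H]2/C(C(=O)OC(C)(C)C)=C\[O-].[K+] | intermediate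
14 | tert-butyl (2E)-3-(methoxymethoxy)-2-[(1S,5S,6R)-2-methylidene-5-(prop-1-en-2-yl)bicyclo[3.1.0]hexan-6-yl]prop-2-enoate | C=C(C)[C@@]12CCC(=C)[C@@H]1[C@H]2/C(C(=O)OC(C)(C)C)=C\OCOC | intermediate
15 | tert-butyl (3aS,6S)-6-(methoxymethoxy)-8-methyl-3-methylidene-1,2,3,3a,6,7-hexahydroazulene-5-carboxylate | CC1=C2CCC(=C)[C@@H]2C=C(C(=O)OC(C)(C)C)[C@@H](OCOC)C1 | intermediate
16 | tert-butyl (3aS,6S)-6-hydroxy-8-methyl-3-methylidene-1,2,3,3a,6,7-hexahydroazulene-5-carboxylate | CC1=C2CCC(=C)[C@@H]2C=C(C(=O)OC(C)(C)C)[C@@H](O)C1 | intermediate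
17 | tert-butyl (3S,3aS,5S,6S)-6-hydroxy-3,8-dimethyl-1,2,3,3a,4,5,6,7-octahydroazulene-5-carboxylate | CC1=C2CC[C@H](C)[C@@H]2C[C@H](C(=O)OC(C)(C)C)[C@@H](O)C1 | intermediate
18 | (3S,3aS,5S,6S)-5-(2-hydroxypropan-2-yl)-3,8-dimethyl-1,2,3,3a,4,5,6,7-octahydroazulen-6-ol | CC1=C2CC[C@H](C)[C@@H]2C[C@H](C(C)(C)O)[C@@H](O)C1 | intermediate
19 | (2E)-3-[4-(acetyloxy)phenyl]prop-2-enoic acid | CC(=O)Oc1ccc(/C=C/C(=O)O)cc1 | starting material
20 | (3S,3aS,5S,6S)-5-(2-hydroxypropan-2-yl)-3,8-dimethyl-1,2,3,3a,4,5,6,7-octahydroazulen-6-yl (2E)-3-[4-(acetyloxy)phenyl]prop-2-enoate | CC1=C2CC[C@H](C)[C@@H]2C[C@H](C(C)(C)O)[C@@H](OC(=O)/C=C/c2ccc(OC(C)=O)cc2)C1 | intermediate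
21 | (3S,3aS,5S,6S)-5-(2-hydroxypropan-2-yl)-3,8-dimethyl-1,2,3,3a,4,5,6,7-octahydroazulen-6-yl (2E)-3-(4-hydroxyphenyl)prop-2-enoate | CC1=C2CC[C@H](C)[C@@H]2C[C@H](C(C)(C)O)[C@@H](OC(=O)/C=C/c2ccc(O)cc2)C1 | target

**Totals**
Total step count: 13. Longest linear sequence: 13 steps (1 → 21).

**Steps most likely to fail**

Step 8. The inward methoxymethoxy group may raise the barrier of the boat transition state so far that, at the temperature then required, one-centre epimerisation of the cyclopropane or thermal degradation of the enol ether and of the skipped triene competes with the rearrangement. The fallback sets out from 12. Formylation as in step 7, but with O-alkylation of the lithium-chelated enolate (LiN(iPr)2, HCO2Et, then MOMCl in THF), should give the (Z)-enol ether F1, in which the oxygen is outward. Its rearrangement should run at 60–80 °C and give the C8-epimeric cycloheptadiene F2. ZnBr2/n-PrSH then gives the 8β-alcohol F3, and Mitsunobu inversion (4-nitrobenzoic acid, PPh3, DIAD) gives the 8α-(4-nitrobenzoate) F4. Methanolysis (K2CO3, MeOH, 0 °C) returns to the route at 16.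

Step 5. The copper carbene may discriminate the two alkene faces insufficiently (or add in part to the isopropenyl group), so that 11 is obtained with low optical purity. The fallback sets out from 10. Achiral Rh2(OAc)4 in CH2Cl2 gives racemic 11, which is resolved by preparative chromatography on a chiral stationary phase (cellulose tris(3,5-dimethylphenylcarbamate)). The wanted enantiomer is 11 itself, where the route is rejoined; the unwanted (1S,5S,6S)-enantiomer F5 is discarded.

Step 10. Iridium-hydride-mediated migration of the exocyclic C4=C15 alkene into conjugation with C1=C10 (which would erase C5), over-reduction of the tetrasubstituted alkene, or incomplete facial control at C4 may occur when both alkenes are reduced in one operation. The fallback sets out from 15, before deprotection. Diimide (2-nitrobenzenesulfonohydrazide, Et3N, CH2Cl2) is a metal-free reductant that does not isomerise alkenes and leaves the enoate and the tetrasubstituted alkene alone. It should reduce only the 1,1-disubstituted exocyclic alkene from the less hindered α face and give the 4β-methyl ether F6. ZnBr2/n-PrSH then gives the hydroxy enoate F7, and the hydroxyl-directed hydrogenation with [Ir(cod)(PCy3)(py)]PF6 has only the C6=C7 enoate left to reduce, returning to the route at 17.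

**Further compounds**
F1 | step 8 | tert-butyl (2Z)-3-(methoxymethoxy)-2-[(1S,5S,6R)-2-methylidene-5-(prop-1-en-2-yl)bicyclo[3.1.0]hexan-6-yl]prop-2-enoate | C=C(C)[C@@]12CCC(=C)[C@@H]1[C@H]2/C(C(=O)OC(C)(C)C)=C/OCOC
F2 | step 8 | tert-butyl (3aS,6R)-6-(methoxymethoxy)-8-methyl-3-methylidene-1,2,3,3a,6,7-hexahydroazulene-5-carboxylate | CC1=C2CCC(=C)[C@@H]2C=C(C(=O)OC(C)(C)C)[C@H](OCOC)C1
F3 | step 8 | tert-butyl (3aS,6R)-6-hydroxy-8-methyl-3-methylidene-1,2,3,3a,6,7-hexahydroazulene-5-carboxylate | CC1=C2CCC(=C)[C@@H]2C=C(C(=O)OC(C)(C)C)[C@H](O)C1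
F4 | step 8 | tert-butyl (3aS,6S)-8-methyl-3-methylidene-6-[(4-nitrobenzoyl)oxy]-1,2,3,3a,6,7-hexahydroazulene-5-carboxylate | CC1=C2CCC(=C)[C@@H]2C=C(C(=O)OC(C)(C)C)[C@@H](OC(=O)c2ccc(cc2)[N+](=O)[O-])C1
F5 | step 5 | tert-butyl 2-[(1S,5S,6S)-2-oxo-5-(prop-1-en-2-yl)bicyclo[3.1.0]hexan-6-yl]acetate | C=C(C)[C@]12CCC(=O)[C@H]1[C@@H]2CC(=O)OC(C)(C)C
F6 | step 10 | tert-butyl (3S,3aR,6S)-6-(methoxymethoxy)-3,8-dimethyl-1,2,3,3a,6,7-hexahydroazulene-5-carboxylate | CC1=C2CC[C@H](C)[C@@H]2C=C(C(=O)OC(C)(C)C)[C@@H](OCOC)C1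
F7 | step 10 | tert-butyl (3S,3aR,6S)-6-hydroxy-3,8-dimethyl-1,2,3,3a,6,7-hexahydroazulene-5-carboxylate | CC1=C2CC[C@H](C)[C@@H]2C=C(C(=O)OC(C)(C)C)[C@@H](O)C1
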